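Gamma gets a larger dose D than beta, D being the free catalyst charged times the minutes: 60.0 mM·min against 42.0 mM·min. Beta also stands longer, 30 min against 10 min, and target made early has longer to be lost, so the size of gamma's lead hangs on what those extra minutes cost.

| setting | red | violet | beta | gamma |
|---|---|---|---|---|
| substrate | 2.8 M | 2.8 M | 2.8 M | 2.8 M |
| free catalyst | 1.9 mM | 7.4 mM | 1.4 mM | 6.0 mM |
| remark | run made earlier | run made earlier |  |  |
| time |  |  | 30 min | 10 min |

| run | time / min | target / % |
|---|---|---|
| red | 1.50 | 5.1 |
| red | 4.00 | 8.4 |
| red | 10.0 | 17.4 |
| red | 20.0 | 27.4 |
| violet | 2.50 | 18.7 |
| violet | 8.00 | 47.2 |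
| violet | 15.0 | 58.7 |
| violet | 20.0 | 56.0 |

(each reading ± 1 percentage point)



* which one finishes higher in amount of target, in percent of the substrate charged ("neither" within 2 percentage points) (beta / gamma / neither)
* amount of target at the end, in percent of the substrate charged, beta
* amount of target at the end, in percent of the substrate charged, gamma

The violet run reads 58.7% at 15.0 min and 56.0% at 20.0 min, so target is being lost as well as made. In a chain of two first-order steps, substrate to target and target onward, making equals losing at the top, and the height of the top as a fraction of the charge equals exp(−λt) at the time of the top. This gives the loss constant λ, the first-order rate at which target disappears, as minus the logarithm of the height divided by the time of the top: read from violet, 0.0355 /min.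

Take λ to run on the clock whatever the catalyst, and let substrate fall pseudo-first-order with constant κ times catalyst. Target is then roughly the made fraction, one minus exp(−κD), times a kept share, exp(−λt) with t taken as half the run, the mean age of the target. Violet's reading of 47.2% at 8.00 min gives κ = 0.0133 /mM/min. The red run, unused so far, serves as a check: the reckoning gives 27.8% at 20.0 min, and the reading is 27.4%.

Beta keeps 58.7% and gamma 83.7%, so my reckoning puts beta at 25.1% and gamma at 46.0%, and gamma is the recipe to charge.

The forecast also picks gamma, with 46% (41% to 50%) for gamma, close to this reckoning. For beta it gives 30% (26% to 34%), higher than this reckoning, reading beta as “equal to red at about 22 min”.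

Beta gives 24.6% and gamma 46.4%, so gamma finishes higher, and over-reaction product stands at 18.4% in beta against 10.6% in gamma.

    substrate + free catalyst → catalyst intermediate A (k = 23.0 /M/min)
    catalyst intermediate A ⇌ catalyst intermediate B (K = 0.410, k = 320 /min)
    catalyst intermediate B → free catalyst + target (k = 300 /min)
    target → over-reaction product (k = 0.0390 /min)

Beta's target divided by its kept share is 41.9%, beside a conversion of 43.0%. Gamma read later, at 15 min, is reckoned with the same λ and κ at 53.4%, and that flask holds 54.0% target.

(The earlier runs and the new flask come from a simulation for substances that don't exist; noise was put on by code.)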